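## Analysis of the target

The target 21 is 8-(2,4-dihydroxy-6-pentylphenoxy)-6-hydroxy-3-pentyl-1H-isochromen-1-one. Ring A is the enol-lactone ring (C1, O2, C3, C4, C4a, C8a), ring B the fused benzene ring (C4a to C8a) and ring C the aryloxy ring (C1' to C6'). Ring A carries pentyl at C3, ring B a hydroxyl at C6 and the ether oxygen at C8, and ring C is a 5-pentylresorcinol joined through C1', the carbon between the C2' hydroxyl and the C6' pentyl group. There is no stereocentre, so every difficulty is one of regiochemistry and bond construction. The sensitive groups are the enol lactone of ring A (opened by hydroxide, alkoxides and amines) and three free phenols on two electron-rich rings, which are acidic and easily oxidised. The hard bond set is the diaryl ether C8–O–C1'. C8 lies ortho to the lactone carbonyl, C1' is flanked by oxygen and by pentyl, and ring C has no activating group for nucleophilic aromatic substitution, so any C–O coupling would meet a doubly ortho-substituted, electron-rich partner. The strategy rests on the pattern of ring C: C2' to C6' carry O, H, O, H and pentyl, which is the pattern of C2 to C6 of a 2,4-dialkoxy-6-pentylpyrylium ion. C1' is then a single carbon that can bring the ether oxygen with it, so the hindered ether is never made by coupling. Rings A and B follow from an orsellinic-type o-toluamide.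

## Retrosynthetic reasoning

Target 21 to 20. The three O–CH3 bonds are cut last. Free phenols would quench the bases and the ylide used earlier, and methyl ethers are the form in which the oxygens of ring C emerge from the pyrylium ion. The forward step is one Lewis-acid dealkylation that must spare the lactone and the diaryl ether.

20 to 19. The C1–O2 bond of ring A is cut, so the lactone carbonyl becomes a tertiary diethylamide and O2 with C3 becomes a ketone. The amide is wanted earlier because it directs benzylic metalation and is inert to a phosphorus ylide. The forward step needs the enol oxygen to displace the amine from a hindered amide.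

19 to 16 and 18. The C3–C4 bond is cut, because C4 is the benzylic methyl carbon of an o-toluamide and C3 with its pentyl chain is a hexanoyl unit. Amide 18 comes from acid chloride 17. The forward step is a lateral metalation followed by one acylation.

16 to 12 and 4 (key disconnection). Ring C is cut at C1'–C2' and C1'–C6'. Cutting at either C–O bond of the ether would lead back to the hindered coupling described above. The chosen cut leaves the ether oxygen on a one-carbon unit, the ylide carbon of 13 generated from salt 12, and gives the other five ring carbons as pyrylium salt 4 with both oxygens and the pentyl chain in place. The forward reaction has to add the ylide carbon to an α-carbon of 4, open the 2H-pyran and reclose by carbonyl olefination.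

12 to 9, and 9 to 7 and 8. The P–CH2 bond is cut to give chloromethyl ether 10, made from O,S-acetal 9, whose O–CH2 bond leads to phenol 7 and sulfide 8. Phenol 7 is the diethylamide of acid 5 (C–N bond). These are standard operations on a small aromatic compound.

4 to 3, and 3 to 1 and 2. The O–CH3 bond at C2 of the pyrylium ion is cut to give pyranone 3, and the bond between the first and second carbon of the pentyl chain leads to the purchasable pyranone 1 and iodide 2. The forward steps are a lateral enolate alkylation and an O-methylation.

## Alternatives that were turned down

Alternative 1: Ring C is cut at C2'–C3' and C4'–C5'. This leads to the 4-aryloxy-3-pentylcyclobutenone A2, which already holds the finished isocoumarin on the C8 oxygen, and to the silyloxyalkyne A3. On heating, A2 should open to a vinylketene that adds A3 in a [2+2] sense. The new cyclobutenone opens, recloses by 6π electrocyclisation and tautomerises to phenol A1 (Danheiser benzannulation), with the free hydroxyl at C2' and the silyl ether at C4'.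
- For: the substitution pattern of ring C follows from the mechanism, and the annulation is an established reaction class, so it is stronger on precedent than the chosen key step. Only desilylation and one demethylation would remain.
- Against: A2 is hard to reach. A 3-alkylcyclobutenone has to be functionalised at C4 by the hindered C8 phenol of an isocoumarin, where substitution competes with opening of the strained enone. A3 is a sensitive reagent that must be prepared. The thermal cascade is run on the most advanced intermediate, with the enol lactone present. The differentiation of the two ring C oxygens is of no use, because both end as free phenols.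
- Comparison: the chosen strategy gives up precedent at the key step, but it places that risk on two short fragments (two and three steps) and keeps the endgame to proven toluamide chemistry.

Alternative 2: Rings B and A are cut together at C7–C8, C5–C6 and C4a–C8a. This gives the ester-tethered 1,7-diyne A5 (an aryloxypropiolate of a homopropargylic alcohol) and ethoxyacetylene A6. A transition-metal-catalysed [2+2+2] cyclotrimerisation would form three C–C bonds and two rings at once and give the dihydroisocoumarin A4.
- For: very high bond economy, a convergent union, and a reaction class with broad precedent for tethered diynes, which the chosen key step lacks.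
- Against: A5 needs an aryl ynol ether of the fully substituted 2,4-dimethoxy-6-pentylphenol, so ring C and its oxygen at C1' must still be made separately. Ynol ethers and A6 are prone to hydration and oligomerisation under the catalyst. The ester tether prefers the conformation in which the two alkynes point apart. The orientation of A6 (ethoxy at C6, not C7) rests on a modest electronic bias. A4 is at the wrong oxidation level, with a C3 stereocentre that is made only to be removed by a dehydrogenation on a substrate with two electron-rich rings and further benzylic positions.
- Comparison: the chosen route forms no stereocentre, needs no redox adjustment and installs the C1' oxygen within the key step.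

Alternative 3: Ring C is cut at C5'–C6' and C3'–C4'. This gives the α-aryloxy enone A8 (a 3-aryloxynon-3-en-2-one carrying the amide-bearing ring on oxygen) and dimethyl malonate A9. Under alkoxide base, A9 should add to the β-carbon of A8, and the methyl ketone enolate should then close onto one ester group (Michael addition, then Claisen condensation) to give the cyclohexane-1,3-dione A7.
- For: this is the classical construction of 5-alkylresorcinols, with cheap reagents and the firmest precedent of the four strategies. As in the chosen route, the ether oxygen is installed early by simple O-alkylation.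
- Against: the acceptor is β-alkylated and carries a donor oxygen on the α-carbon, and both slow conjugate addition and favour γ-deprotonation. A8 needs a regiocontrolled aldol condensation at the oxygen-bearing carbon of an aryloxyacetone. A7 is a mixture of stereoisomers that must still be saponified, decarboxylated and dehydrogenated. Aromatisation can also occur by formal loss of the aryloxy group (elimination across C1'–C6', then tautomerisation), which needs no oxidant and would destroy the ether. The two new phenols must then be protected before the lateral metalation.
- Comparison: that is four to five operations after ring closure, against none in the pyrylium route, where ring C appears aromatic, at the right oxidation level and already as its dimethyl ether.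

Key step: step 6

Remark: compounds 1, 2, 5, 8 and 17 are taken as purchasable; 14 and 15 are drawn for addition of the ylide at the pentyl-bearing α-carbon of 4 (14 as a mixture of diastereomers, 15 as a mixture of isomers about its C2=C3 bond), and addition at the methoxy-bearing α-carbon would lead through the isomeric adducts to the same product 16.

## Route

Step 1
Reactants: 1 (4-methoxy-6-methyl-2H-pyran-2-one) and 2 (1-iodobutane)
Product: 3 4-methoxy-6-pentyl-2H-pyran-2-one
Conditions: LiN(i-Pr)2 (1.05 equiv), THF, −78 °C; 2, DMPU, −78 → −20 °C
Reagents that add atoms: none
Why: Deprotonation of the 6-methyl group gives the linearly conjugated (vinylogous ester) enolate, whose terminal carbon is alkylated by the primary iodide in an SN2 reaction promoted by DMPU; this lateral alkylation of 6-methyl-4-methoxypyran-2-ones is known enolate chemistry and installs the pentyl chain in one step.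

Step 2
Reactants: 3 (4-methoxy-6-pentyl-2H-pyran-2-one)
Product: 4 2,4-dimethoxy-6-pentylpyrylium tetrafluoroborate
Conditions: Me3OBF4 (1.1 equiv), CH2Cl2, rt, argon; Et2O (precipitation)
Reagents that add atoms: trimethyloxonium tetrafluoroborate, C[O+](C)C.F[B-](F)(F)F
Why: O-Methylation of the lactone carbonyl oxygen by the trialkyloxonium salt; the 4-methoxy group makes this oxygen the most nucleophilic site (vinylogous carbonate), the product is an aromatic pyrylium ion, and tetrafluoroborate cannot remove the new methyl group again. The salt is moisture-sensitive and should be used directly.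

Step 3
Reactants: 5 (everninic acid, 2-hydroxy-4-methoxy-6-methylbenzoic acid)
Product: 7 N,N-diethyl-2-hydroxy-4-methoxy-6-methylbenzamide, via 2-hydroxy-4-methoxy-6-methylbenzoyl chloride 6 (not isolated)
Conditions: (COCl)2, DMF (cat.), CH2Cl2, 0 °C → rt; evaporate; Et2NH (4 equiv), CH2Cl2, 0 °C → rt
Reagents that add atoms: diethylamine, CCNCC; oxalyl chloride, O=C(Cl)C(=O)Cl (chlorine of 6 only)
Why: Acid chloride formation under Vilsmeier-type catalysis, then acylation of the amine; the ortho hydroxyl is held in a hydrogen bond and any ester formed on it is cleaved by the excess amine, so the phenol should need no protection.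

Step 4
Reactants: 7 (N,N-diethyl-2-hydroxy-4-methoxy-6-methylbenzamide) and 8 (chloromethyl methyl sulfide)
Product: 9 N,N-diethyl-4-methoxy-2-methyl-6-[(methylsulfanyl)methoxy]benzamide
Conditions: NaH, DMF, 0 °C; 8, NaI (cat.), 0 °C → rt
Reagents that add atoms: none
Why: Williamson ether synthesis; NaH deprotonates the hydrogen-bonded phenol completely and the phenoxide displaces the activated chloride of the α-chloro sulfide with iodide catalysis (Finkelstein exchange), giving the O,S-acetal that is the usual precursor of an aryl chloromethyl ether.

Step 5
Reactants: 9 (N,N-diethyl-4-methoxy-2-methyl-6-[(methylsulfanyl)methoxy]benzamide)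
Product: 12 {[2-(diethylcarbamoyl)-5-methoxy-3-methylphenoxy]methyl}triphenylphosphonium tetrafluoroborate, via chloromethyl ether 10 (not isolated), via phosphonium chloride 11 (not isolated)
Conditions: SO2Cl2 (1.0 equiv), cyclohexene, CH2Cl2, −78 → 0 °C; evaporate; PPh3, MeCN, rt → 50 °C; CH2Cl2/aq. NaBF4
Reagents that add atoms: triphenylphosphine, c1ccc(cc1)P(c1ccccc1)c1ccccc1; sodium tetrafluoroborate, [Na+].F[B-](F)(F)F; sulfuryl chloride, O=S(=O)(Cl)Cl (chlorine of 10 and 11 only)
Why: SO2Cl2 chlorinates sulfur to a chlorosulfonium ion that fragments to the oxocarbenium ion and MeSCl (trapped by cyclohexene), and chloride gives α-chloro ether 10; the sulfide should react far faster than the arene at −78 °C. The α-chloro ether alkylates PPh3 readily, as in the preparation of alkoxymethylphosphonium salts, and the anion exchange removes chloride, which could dealkylate the methoxypyrylium ion in step 6.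

Step 6
Reactants: 12 ({[2-(diethylcarbamoyl)-5-methoxy-3-methylphenoxy]methyl}triphenylphosphonium tetrafluoroborate) and 4 (2,4-dimethoxy-6-pentylpyrylium tetrafluoroborate)
Product: 16 N,N-diethyl-2-(2,4-dimethoxy-6-pentylphenoxy)-4-methoxy-6-methylbenzamide, via phosphorus ylide 13 (not isolated), via 2H-pyran adduct 14 (not isolated), via ring-opened dienoate phosphonium salt 15 (not isolated)
Conditions: 12, KN(SiMe3)2 (1.0 equiv), THF, −78 °C; add to 4 (1.2 equiv, suspension), THF, −78 → 0 °C; KN(SiMe3)2 (1.0 equiv), −78 °C → rt, then 65 °C
Reagents that add atoms: none
Why: Proposed new method: deprotonation of 12 gives the α-aryloxy ylide 13, whose carbon adds to an α-carbon of the pyrylium ion of 4, drawn at C6 (the pentyl-bearing carbon, the only ring position without a donor oxygen substituent of its own), to give 2H-pyran 14, which opens by 6π electrocycloreversion (or, after deprotonation, by E1cB loss of the ring oxygen) to the dienoate phosphonium salt 15. The second equivalent of base removes the P–CH(OAr) proton, which is allylic and doubly vinylogous to the ester, and the new ylide carbon attacks the ester carbonyl carbon; the betaine/oxaphosphetane then loses Ph3P=O, so that C1'=C2' forms and ring C is aromatic at once, with the ester methoxy group kept as the C2' ether. The closest known reaction type is the conversion of 2,4,6-triarylpyrylium salts into benzenes with alkylidenetriphenylphosphoranes, supported by the azulene synthesis from alkylpyrylium salts and cyclopentadienide, in which a carbanion adds at the α-carbon of an alkyl-substituted pyrylium ion and the opened chain recloses by condensation; alkoxy groups on the pyrylium ion, an α-aryloxy ylide and an ester as olefination acceptor have not been combined in this way. Ring C closes as a six-membered carbocycle by intramolecular Wittig olefination, a 6-exo-trig attack on the carbonyl group that is equivalent to disrotatory 6π closure of the trienolate form of the ylide, and the cis geometry needed at the C5'=C6' bond is reachable because 14 and 15 interconvert. No stereocentre is formed. The step needs carbon attack at an α-position in preference to attack at C4 (a 4H-pyran that can only shed a methoxy group), to addition–elimination of a methoxy group and to proton abstraction from the pentyl α-CH2, whereas attack at C2 is tolerated, because its 2H-pyran opens to the pentyl ketone and closes by the ketone Wittig reaction to the same arene 16. This should be secured by the concentration of positive charge next to the ring oxygen, the greater hindrance and donor stabilisation at C4, the reversibility of proton transfer against the irreversibility of ring opening, the low temperature, and the tetrafluoroborate counter-ions, which cannot dealkylate the methoxypyrylium ion. The twisted, doubly ortho-substituted diethylamide should not be attacked by the ylide at −78 °C, so no benzofuran is expected.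

Step 7
Reactants: 17 (hexanoyl chloride)
Product: 18 N-methoxy-N-methylhexanamide
Conditions: MeNHOMe·HCl, Et3N (2.2 equiv), CH2Cl2, 0 °C → rt
Reagents that add atoms: N,O-dimethylhydroxylamine hydrochloride, CNOC.Cl
Why: Schotten–Baumann-type acylation of N,O-dimethylhydroxylamine by the acid chloride; it provides an acyl donor that accepts a carbanion only once.

Step 8
Reactants: 16 (N,N-diethyl-2-(2,4-dimethoxy-6-pentylphenoxy)-4-methoxy-6-methylbenzamide) and 18 (N-methoxy-N-methylhexanamide)
Product: 19 N,N-diethyl-2-(2,4-dimethoxy-6-pentylphenoxy)-4-methoxy-6-(2-oxoheptyl)benzamide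
Conditions: LiN(i-Pr)2 (1.2 equiv), THF, −78 °C; 18 (1.5 equiv), −78 → 0 °C; aq. NH4Cl
Reagents that add atoms: none
Why: Amide-directed lateral lithiation of the o-toluamide; both positions ortho to the amide are substituted and ring C has no hydrogen ortho to the ether oxygen, so the benzylic methyl group is the only site the amide activates. The benzylic anion adds to the N-methoxy-N-methylamide, and the chelated tetrahedral intermediate releases the ketone only on work-up, which prevents double addition and enolisation of the product in the flask.

Step 9
Reactants: 19 (N,N-diethyl-2-(2,4-dimethoxy-6-pentylphenoxy)-4-methoxy-6-(2-oxoheptyl)benzamide)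
Product: 20 8-(2,4-dimethoxy-6-pentylphenoxy)-6-methoxy-3-pentyl-1H-isochromen-1-one
Conditions: AcOH, 110 °C
Reagents that add atoms: none
Why: Acid-catalysed enol lactonisation; the enol oxygen of the ketone adds to the protonated amide carbonyl in a 6-exo-trig closure and the amine leaves as its ammonium acetate, which makes the exchange irreversible and gives the conjugated isocoumarin. Aryl methyl ethers and the diaryl ether are stable to hot acetic acid.

Step 10
Reactants: 20 (8-(2,4-dimethoxy-6-pentylphenoxy)-6-methoxy-3-pentyl-1H-isochromen-1-one)
Product: 21 8-(2,4-dihydroxy-6-pentylphenoxy)-6-hydroxy-3-pentyl-1H-isochromen-1-one (the target)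
Conditions: BBr3 (8 equiv), CH2Cl2, −78 °C → rt; H2O
Reagents that add atoms: none
Why: Lewis-acid dealkylation; BBr3 coordinates each methoxy oxygen, bromide removes the methyl group by SN2, and the aryloxyboranes are hydrolysed on work-up. The diaryl ether has no sp3 carbon on oxygen and the conjugated lactone is only coordinated, so both should survive.

## Compound list

1 | 4-methoxy-6-methyl-2H-pyran-2-one | Cc1cc(OC)cc(=O)o1 | starting material
2 | 1-iodobutane | CCCCI | starting material
3 | 4-methoxy-6-pentyl-2H-pyran-2-one | CCCCCc1cc(OC)cc(=O)o1 | intermediate
4 | 2,4-dimethoxy-6-pentylpyrylium tetrafluoroborate | CCCCCc1cc(OC)cc(OC)[o+]1.F[B-](F)(F)F | intermediate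
5 | everninic acid (2-hydroxy-4-methoxy-6-methylbenzoic acid) | Cc1cc(OC)cc(O)c1C(=O)O | starting material
6 | 2-hydroxy-4-methoxy-6-methylbenzoyl chloride (formed in the flask) | Cc1cc(OC)cc(O)c1C(=O)Cl | intermediate
7 | N,N-diethyl-2-hydroxy-4-methoxy-6-methylbenzamide | CCN(CC)C(=O)c1c(C)cc(OC)cc1O | intermediate
8 | chloromethyl methyl sulfide | CSCCl | starting material
9 | N,N-diethyl-4-methoxy-2-methyl-6-[(methylsulfanyl)methoxy]benzamide | CCN(CC)C(=O)c1c(C)cc(OC)cc1OCSC | intermediate
10 | 2-(chloromethoxy)-N,N-diethyl-4-methoxy-6-methylbenzamide (formed in the flask) | CCN(CC)C(=O)c1c(C)cc(OC)cc1OCCl | intermediate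
11 | {[2-(diethylcarbamoyl)-5-methoxy-3-methylphenoxy]methyl}triphenylphosphonium chloride (formed in the flask) | CCN(CC)C(=O)c1c(C)cc(OC)cc1OC[P+](c1ccccc1)(c1ccccc1)c1ccccc1.[Cl-] | intermediate
12 | {[2-(diethylcarbamoyl)-5-methoxy-3-methylphenoxy]methyl}triphenylphosphonium tetrafluoroborate | CCN(CC)C(=O)c1c(C)cc(OC)cc1OC[P+](c1ccccc1)(c1ccccc1)c1ccccc1.F[B-](F)(F)F | intermediate
13 | N,N-diethyl-4-methoxy-2-methyl-6-[(triphenyl-λ5-phosphanylidene)methoxy]benzamide (ylide, formed in the flask) | CCN(CC)C(=O)c1c(C)cc(OC)cc1OC=P(c1ccccc1)(c1ccccc1)c1ccccc1 | intermediate
14 | {[2-(diethylcarbamoyl)-5-methoxy-3-methylphenoxy](4,6-dimethoxy-2-pentyl-2H-pyran-2-yl)methyl}triphenylphosphonium tetrafluoroborate (mixture of diastereomers, formed in the flask) | CCCCCC1(C(Oc2cc(OC)cc(C)c2C(=O)N(CC)CC)[P+](c2ccccc2)(c2ccccc2)c2ccccc2)C=C(OC)C=C(OC)O1.F[B-](F)(F)F | intermediate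
15 | {(4E)-1-[2-(diethylcarbamoyl)-5-methoxy-3-methylphenoxy]-4,6-dimethoxy-6-oxo-2-pentylhexa-2,4-dien-1-yl}triphenylphosphonium tetrafluoroborate (mixture of isomers about C2=C3, formed in the flask) | COC(=O)/C=C(OC)\C=C(CCCCC)C(Oc1cc(OC)cc(C)c1C(=O)N(CC)CC)[P+](c1ccccc1)(c1ccccc1)c1ccccc1.F[B-](F)(F)F | intermediate
16 | N,N-diethyl-2-(2,4-dimethoxy-6-pentylphenoxy)-4-methoxy-6-methylbenzamide | CCCCCc1cc(OC)cc(OC)c1Oc1cc(OC)cc(C)c1C(=O)N(CC)CC | intermediate
17 | hexanoyl chloride | CCCCCC(=O)Cl | starting material
18 | N-methoxy-N-methylhexanamide | CCCCCC(=O)N(C)OC | intermediate
19 | N,N-diethyl-2-(2,4-dimethoxy-6-pentylphenoxy)-4-methoxy-6-(2-oxoheptyl)benzamide | CCCCCC(=O)Cc1cc(OC)cc(Oc2c(OC)cc(OC)cc2CCCCC)c1C(=O)N(CC)CC | intermediate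
20 | 8-(2,4-dimethoxy-6-pentylphenoxy)-6-methoxy-3-pentyl-1H-isochromen-1-one | CCCCCc1cc2cc(OC)cc(Oc3c(OC)cc(OC)cc3CCCCC)c2c(=O)o1 | intermediate
21 | 8-(2,4-dihydroxy-6-pentylphenoxy)-6-hydroxy-3-pentyl-1H-isochromen-1-one | CCCCCc1cc2cc(O)cc(Oc3c(O)cc(O)cc3CCCCC)c2c(=O)o1 | target

## Step count and least certain steps

Total step count: 10. Longest linear sequence: 7 steps (steps 3, 4, 5, 6, 8, 9 and 10, from 5).

Step 6 (key step, proposed new method). The most likely failures are:
- addition of the ylide at C4, or addition–elimination at a methoxy-bearing carbon, because both carry oxocarbenium character and lead to pyranylidene products that cannot open;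
- proton transfer from the pentyl α-CH2 of the pyrylium ion to the basic ylide, which would stall the reaction before ring opening;
- thermal decay of the α-aryloxy ylide before it is consumed.

The fallback uses known chemistry, sets out from 7 and comes back at 16. Commercial 1,3-dimethoxy-5-pentylbenzene F1 is iodinated with N-iodosuccinimide in MeCN at the position between the pentyl chain and a methoxy group (para to the other methoxy group) to give 1-iodo-2,4-dimethoxy-6-pentylbenzene F2. F2 is joined to phenol 7 by Ullmann-type C–O coupling (CuI, picolinic acid, K3PO4, DMSO, 90–110 °C) to give 16. Coupling a doubly ortho-substituted, electron-rich aryl iodide is demanding but is a known reaction type, and steps 1, 2, 4 and 5 would fall away.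

Step 5. Electrophilic chlorination or sulfenylation of the electron-rich ring may compete with chlorination at sulfur. The α-chloro ether may also be lost by hydrolysis, or by participation of the neighbouring amide oxygen before the phosphine is added. The fallback sets out from 7 and comes back at 10. Phenol 7 is alkylated with ethyl bromoacetate F3 (K2CO3, DMF) to ethyl 2-[2-(diethylcarbamoyl)-5-methoxy-3-methylphenoxy]acetate F4. Saponification (LiOH, THF/H2O) gives 2-[2-(diethylcarbamoyl)-5-methoxy-3-methylphenoxy]acetic acid F5. Chlorodecarboxylation (Pb(OAc)4, LiCl, benzene, 80 °C, Kochi reaction) gives chloromethyl ether 10 without any electrophilic chlorine or sulfur reagent. Quaternisation and anion exchange then follow as in step 5.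

Step 1. Metalation at C3 of the pyranone ring may compete with deprotonation of the methyl group. Slow alkylation by a primary iodide also allows proton exchange between product and enolate, which leads to double alkylation and recovered 1. The fallback sets out from 1 and comes back at 3. The same enolate (LiN(i-Pr)2, THF, −78 °C) is added to butanal F6, a much faster electrophile, to give 6-(2-hydroxypentyl)-4-methoxy-2H-pyran-2-one F7 (racemic). Acid-catalysed dehydration (TsOH, toluene, reflux) gives 4-methoxy-6-[(1E)-pent-1-en-1-yl]-2H-pyran-2-one F8. Hydrogenation of the side-chain alkene (H2, Pd/C, EtOAc, stopped after one equivalent) gives 3.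

Step 8. Proton transfer from the α-CH2 of 18 to the benzylic anion, or condensation of the anion with the amide group of unreacted 16, may compete with acylation, and metalation of the twisted, hindered amide may be incomplete. The fallback sets out from 16 and comes back at 19. The lateral anion is trapped with hexanal F9 to give N,N-diethyl-2-(2,4-dimethoxy-6-pentylphenoxy)-6-(2-hydroxyheptyl)-4-methoxybenzamide F10 (racemic). Oxidation with Dess–Martin periodinane (CH2Cl2, rt) gives ketone 19.

## Further compounds

F1 | step 6 | 1,3-dimethoxy-5-pentylbenzene (purchased) | CCCCCc1cc(OC)cc(OC)c1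
F2 | step 6 | 1-iodo-2,4-dimethoxy-6-pentylbenzene | CCCCCc1cc(OC)cc(OC)c1I
F3 | step 5 | ethyl bromoacetate (purchased) | CCOC(=O)CBr
F4 | step 5 | ethyl 2-[2-(diethylcarbamoyl)-5-methoxy-3-methylphenoxy]acetate | CCOC(=O)COc1cc(OC)cc(C)c1C(=O)N(CC)CC
F5 | step 5 | 2-[2-(diethylcarbamoyl)-5-methoxy-3-methylphenoxy]acetic acid | OC(=O)COc1cc(OC)cc(C)c1C(=O)N(CC)CC
F6 | step 1 | butanal (purchased) | CCCC=O
F7 | step 1 | 6-(2-hydroxypentyl)-4-methoxy-2H-pyran-2-one (racemic) | CCCC(O)Cc1cc(OC)cc(=O)o1
F8 | step 1 | 4-methoxy-6-[(1E)-pent-1-en-1-yl]-2H-pyran-2-one | CCC/C=C/c1cc(OC)cc(=O)o1
F9 | step 8 | hexanal (purchased) | CCCCCC=O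
F10 | step 8 | N,N-diethyl-2-(2,4-dimethoxy-6-pentylphenoxy)-6-(2-hydroxyheptyl)-4-methoxybenzamide (racemic) | CCCCCC(O)Cc1cc(OC)cc(Oc2c(OC)cc(OC)cc2CCCCC)c1C(=O)N(CC)CC
A1 | alternative 1 | 8-[2-hydroxy-6-pentyl-4-(triisopropylsilyloxy)phenoxy]-6-methoxy-3-pentyl-1H-isochromen-1-one | CCCCCc1cc(O[Si](C(C)C)(C(C)C)C(C)C)cc(O)c1Oc1cc(OC)cc2cc(CCCCC)oc(=O)c12
A2 | alternative 1 | 6-methoxy-8-[(4-oxo-2-pentylcyclobut-2-en-1-yl)oxy]-3-pentyl-1H-isochromen-1-one (racemic) | CCCCCC1=CC(=O)C1Oc1cc(OC)cc2cc(CCCCC)oc(=O)c12
A3 | alternative 1 | (ethynyloxy)triisopropylsilane | C#CO[Si](C(C)C)(C(C)C)C(C)C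
A4 | alternative 2 | 8-(2,4-dimethoxy-6-pentylphenoxy)-6-ethoxy-3-pentyl-3,4-dihydro-1H-isochromen-1-one (racemic) | CCCCCC1Cc2cc(OCC)cc(Oc3c(OC)cc(OC)cc3CCCCC)c2C(=O)O1
A5 | alternative 2 | non-1-yn-4-yl 3-(2,4-dimethoxy-6-pentylphenoxy)prop-2-ynoate (racemic) | C#CCC(CCCCC)OC(=O)C#COc1c(OC)cc(OC)cc1CCCCC
A6 | alternative 2 | ethoxyacetylene (ethoxyethyne) | C#COCC
A7 | alternative 3 | methyl 3-[2-(diethylcarbamoyl)-5-methoxy-3-methylphenoxy]-4,6-dioxo-2-pentylcyclohexane-1-carboxylate (mixture of diastereomers) | CCCCCC1C(C(=O)OC)C(=O)CC(=O)C1Oc1cc(OC)cc(C)c1C(=O)N(CC)CC
A8 | alternative 3 | N,N-diethyl-4-methoxy-2-methyl-6-[(2-oxonon-3-en-3-yl)oxy]benzamide | CCCCCC=C(Oc1cc(OC)cc(C)c1C(=O)N(CC)CC)C(C)=O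
A9 | alternative 3 | dimethyl malonate | COC(=O)CC(=O)OC
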